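**Plan**

1. Retrosynthesis: the lactone C–O bond is cut first. Next, in one operation, the two neighbouring ring B bonds to carbon are cut: ring carbon to alkenyl carbon (taken back to an alkyne) and ring carbon to formyl carbon (taken back to a Weinreb amide). Then the diaryl ether C–O bond is cut, and the side chain is cut at the alkyne and between the two carbinol carbons.
2. Enabling feature: ring B is contiguously tetrasubstituted, and the carbon holding the alkene lies between the carbon bonded to the ring A oxygen and the carbon bearing the formyl group. An iodide at that middle carbon has one ortho position blocked by the aryloxy group and a single ortho C–H, at the future formyl carbon.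
3. Forward: ring A boronic acid and 2-iodo-4-methoxyphenol give the diaryl ether iodide; hexanal gives the protected syn-diol alkyne; a three-component palladium/norbornene coupling joins chain, ring B and the acyl carbon without closing a ring.
4. The only ring formed, the 12-membered lactone, is closed late by Yamaguchi esterification after amide reduction, semi-hydrogenation and fluoride unmasking; BCl3 then frees the phenol and the allylic alcohol.
5. Stereochemistry: both S carbinol centres come from one reagent-controlled (Z)-γ-alkoxyallylboration of hexanal; the Z alkene comes from Lindlar semi-hydrogenation.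

Key step: step 8

Remark: the target is read from the SMILES as S at both carbinol carbons with a Z alkene; allyl methoxymethyl ether, 2-iodo-4-methoxyphenol and N-methoxy-N-methylcarbamoyl chloride are taken as purchasable.

**Route**

Step 1
Reactants: 1 5-bromo-2-methylbenzoic acid
Product: 2 2-(trimethylsilyl)ethyl 5-bromo-2-methylbenzoate
Conditions: Me3SiCH2CH2OH, EDC·HCl, DMAP (cat.), CH2Cl2, 0 °C → rt
Reagents that add atoms: 2-(trimethylsilyl)ethanol, C[Si](C)(C)CCO
Why: Carbodiimide activation with DMAP catalysis (Steglich esterification) should esterify the ortho-toluic acid with the primary alcohol, giving an ester that fluoride later removes together with the silyl ether.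

Step 2
Reactants: 2 2-(trimethylsilyl)ethyl 5-bromo-2-methylbenzoate
Product: 3 [4-methyl-3-{[2-(trimethylsilyl)ethoxy]carbonyl}phenyl]boronic acid
Conditions: B2(OH)4, PdCl(XPhos)(2′-aminobiphenyl-2-yl) (second-generation XPhos palladacycle, 1 mol %), XPhos, KOAc, EtOH, 80 °C; aqueous work-up
Reagents that add atoms: tetrahydroxydiboron, OB(O)B(O)O
Why: Palladium-catalysed Miyaura-type borylation of the aryl bromide with tetrahydroxydiboron should give the free boronic acid directly, the form that couples best with phenols under copper, without an organolithium that the ester would not survive.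

Step 3
Reactants: 3 [4-methyl-3-{[2-(trimethylsilyl)ethoxy]carbonyl}phenyl]boronic acid; 4 2-iodo-4-methoxyphenol
Product: 5 2-(trimethylsilyl)ethyl 5-(2-iodo-4-methoxyphenoxy)-2-methylbenzoate
Conditions: Cu(OAc)2 (1 equiv.), pyridine (5 equiv.), 4 Å molecular sieves, CH2Cl2, air, rt
Reagents that add atoms: none
Why: Chan–Lam oxidative coupling at room temperature should form the diaryl ether C–O bond while leaving the ortho C–I bond untouched, which a heated Ullmann or a palladium-catalysed etherification would not.

Step 4
Reactants: 6 hexanal; 7 allyl methoxymethyl ether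
Product: 11 (3S,4S)-3-(methoxymethoxy)non-1-en-4-ol, via Z-alkoxyallyllithium 8 (not isolated), via Z-alkoxyallylborane 9 (not isolated), via borinate adduct 10 (not isolated)
Conditions: 7, s-BuLi, THF, −78 °C; (+)-Ipc2BOMe, −78 °C; BF3·OEt2, then 6, −78 °C → rt; 3 M NaOH, 30 % H2O2, rt
Reagents that add atoms: none
Why: Brown (Z)-γ-alkoxyallylboration, in which kinetic lithiation gives the chelated Z-allyl anion, boron transfer gives 9, and a closed chair transition state with the isopinocampheyl groups from (−)-α-pinene directing the allyl carbon to the Re face of hexanal should set both carbinol centres at once, syn to each other and 3S,4S.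

Step 5
Reactants: 11 (3S,4S)-3-(methoxymethoxy)non-1-en-4-ol
Product: 12 tert-butyldimethyl{[(3S,4S)-3-(methoxymethoxy)non-1-en-4-yl]oxy}silane
Conditions: TBSCl, imidazole, DMAP (cat.), DMF, rt
Reagents that add atoms: tert-butyldimethylsilyl chloride, CC(C)(C)[Si](C)(C)Cl
Why: Silyl ether formation under imidazole catalysis masks the future lactone oxygen with a group that is orthogonal to the methoxymethyl ether and removable by fluoride, under conditions that cannot touch the acetal.

Step 6
Reactants: 12 tert-butyldimethyl{[(3S,4S)-3-(methoxymethoxy)non-1-en-4-yl]oxy}silane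
Product: 14 (2R,3S)-3-(tert-butyldimethylsilyloxy)-2-(methoxymethoxy)octanal, via ozonide 13 (not isolated)
Conditions: O3, CH2Cl2, −78 °C; then PPh3, −78 °C → rt
Reagents that add atoms: ozone, [O-][O+]=O
Why: Ozonolysis of the terminal alkene with reductive work-up excises the methylene carbon and should give the α-alkoxy aldehyde under cold, neutral conditions that leave both stereocentres untouched (the descriptor at C2 changes only because the priorities change).

Step 7
Reactants: 14 (2R,3S)-3-(tert-butyldimethylsilyloxy)-2-(methoxymethoxy)octanal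
Product: 15 (3S,4S)-4-(tert-butyldimethylsilyloxy)-3-(methoxymethoxy)non-1-yne
Conditions: dimethyl (1-diazo-2-oxopropyl)phosphonate, K2CO3, MeOH, 0 °C → rt
Reagents that add atoms: dimethyl (1-diazo-2-oxopropyl)phosphonate, COP(=O)(OC)C(=[N+]=[N-])C(C)=O
Why: Ohira–Bestmann (Seyferth–Gilbert) homologation converts the aldehyde into the terminal alkyne under mild carbonate/methanol conditions that normally leave α-alkoxy stereocentres intact.

Step 8
Reactants: 5 2-(trimethylsilyl)ethyl 5-(2-iodo-4-methoxyphenoxy)-2-methylbenzoate; 15 (3S,4S)-4-(tert-butyldimethylsilyloxy)-3-(methoxymethoxy)non-1-yne; 16 N-methoxy-N-methylcarbamoyl chloride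
Product: 17 2-(trimethylsilyl)ethyl 5-{2-[(3S,4S)-4-(tert-butyldimethylsilyloxy)-3-(methoxymethoxy)non-1-yn-1-yl]-4-methoxy-3-[methoxy(methyl)carbamoyl]phenoxy}-2-methylbenzoate
Conditions: Pd(OAc)2 (10 mol %), P(2-furyl)3 (25 mol %), norbornene (1.5 equiv.), Cs2CO3 (3 equiv.), 16 (2 equiv.), toluene, 100 °C; 15 (1.3 equiv.) added by syringe pump over 8 h
Reagents that add atoms: none
Why: Proposed new method: zerovalent palladium should insert into the C–I bond of 5, norbornene should insert into the aryl–palladium bond, and the alkylpalladium should close the aryl–norbornyl palladacycle at the only ortho C–H (between the iodide carbon and the methoxy carbon); oxidative addition of 16 then gives a tetravalent palladium carbamoyl species, reductive elimination forms the ring B–carbonyl bond, and with both ortho positions filled norbornene is expelled by β-carbon elimination. The resulting divalent arylpalladium should be intercepted by the acetylide of 15 (copper-free Sonogashira-type termination), and reductive elimination forms the ring B–alkyne bond. The closest known reaction types are the Catellani ortho-acylation of aryl iodides with acyl chlorides or anhydrides and Catellani ortho-functionalisation with ipso-alkynylation by terminal alkynes; a carbamoyl chloride as acyl donor and palladation beside a methoxy group are the untested elements. No ring is closed and no stereocentre is formed, and the two carbinol centres of 15 carry no proton that carbonate in toluene should remove. The step needs ortho-acylation to precede ipso-alkynylation and both to outrun direct alkynylation of 5: the aryloxy group leaves a single ortho C–H, excess norbornene traps the arylpalladium before the alkyne can, 16 is present in excess, and 15 is kept at low concentration by slow addition.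

Step 9
Reactants: 17 alkynyl Weinreb amide (named in step 8)
Product: 18 2-(trimethylsilyl)ethyl 5-{2-[(3S,4S)-4-(tert-butyldimethylsilyloxy)-3-(methoxymethoxy)non-1-yn-1-yl]-3-formyl-4-methoxyphenoxy}-2-methylbenzoate
Conditions: i-Bu2AlH (1.2 equiv.), THF, −78 °C; aq. KNaC4H4O6
Reagents that add atoms: none
Why: Weinreb amide reduction, in which hydride addition gives an N-methoxy aluminium chelate that is stable at −78 °C and collapses to the aldehyde only on work-up, should be faster at the amide flanked by a linear alkyne than at the ortho-methyl-shielded benzoate ester.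

Step 10
Reactants: 18 alkynyl aldehyde (named in step 9)
Product: 19 2-(trimethylsilyl)ethyl 5-{2-[(1Z,3S,4S)-4-(tert-butyldimethylsilyloxy)-3-(methoxymethoxy)non-1-en-1-yl]-3-formyl-4-methoxyphenoxy}-2-methylbenzoate
Conditions: H2 (1 atm), Pd/CaCO3 poisoned with Pb(OAc)2 (Lindlar catalyst), quinoline, EtOAc, rt
Reagents that add atoms: none
Why: Lindlar semi-hydrogenation delivers both hydrogens to one face of the alkyne on the poisoned palladium surface and should stop at the Z alkene, the aryl aldehyde and the ethers being inert under these conditions.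

Step 11
Reactants: 19 Z-alkenyl aldehyde (named in step 10)
Product: 20 5-{3-formyl-2-[(1Z,3S,4S)-4-hydroxy-3-(methoxymethoxy)non-1-en-1-yl]-4-methoxyphenoxy}-2-methylbenzoic acid
Conditions: Bu4NF (4 equiv.), THF, 0 °C → rt; then 0.5 M aq. HCl to pH 4 at 0 °C
Reagents that add atoms: none
Why: Fluoride-induced desilylation cleaves the silyl ether and, by β-elimination of ethene from the 2-(trimethylsilyl)ethyl ester, should free the carboxylic acid in the same operation while acetal, aldehyde and alkene are untouched.

Step 12
Reactants: 20 seco acid (named in step 11)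
Product: 22 O-methyl O-methoxymethyl macrolactone, via mixed anhydride 21 (not isolated)
Conditions: 2,4,6-Cl3C6H2COCl, Et3N, THF, rt; then slow addition to DMAP, toluene, 80 °C (final 1 mM)
Reagents that add atoms: none
Why: Yamaguchi macrolactonisation, in which DMAP attacks the less shielded toluoyl carbonyl of the mixed anhydride and the acylpyridinium is captured by the C4 hydroxyl under high dilution, should close the 12-membered ring (favoured by the cis-alkene and diaryl ether turns) with retention at the carbinol carbon because its C–O bond is not broken.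

Step 13
Reactants: 22 O-methyl O-methoxymethyl macrolactone
Product: 23 target macrolide CNP0238900.1
Conditions: BCl3 (4 equiv.), CH2Cl2, −78 → −20 °C; aq. NaHCO3
Reagents that add atoms: none
Why: Lewis-acid ether cleavage with BCl3, chelated between the formyl oxygen and the neighbouring methoxy oxygen, should demethylate that ether selectively at low temperature and also cleave the methoxymethyl acetal, while the hindered benzoate lactone and the diaryl ether stay intact.

**Compound list**

1 | 5-bromo-2-methylbenzoic acid | Cc1ccc(Br)cc1C(=O)O | starting material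
2 | 2-(trimethylsilyl)ethyl 5-bromo-2-methylbenzoate | Cc1ccc(Br)cc1C(=O)OCC[Si](C)(C)C | intermediate
3 | [4-methyl-3-{[2-(trimethylsilyl)ethoxy]carbonyl}phenyl]boronic acid | Cc1ccc(B(O)O)cc1C(=O)OCC[Si](C)(C)C | intermediate
4 | 2-iodo-4-methoxyphenol | COc1ccc(O)c(I)c1 | starting material
5 | 2-(trimethylsilyl)ethyl 5-(2-iodo-4-methoxyphenoxy)-2-methylbenzoate | Cc1ccc(Oc2ccc(OC)cc2I)cc1C(=O)OCC[Si](C)(C)C | intermediate
6 | hexanal | CCCCCC=O | starting material
7 | allyl methoxymethyl ether, 3-(methoxymethoxy)prop-1-ene | C=CCOCOC | starting material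
8 | (Z)-[3-(methoxymethoxy)allyl]lithium | [Li]C/C=C\OCOC | intermediate
9 | (Z)-[3-(methoxymethoxy)allyl]diisopinocampheylborane from (+)-Ipc2BOMe | COCO/C=C\CB([C@H]1C[C@H]2C[C@@H]([C@@H]1C)C2(C)C)[C@H]1C[C@H]2C[C@@H]([C@@H]1C)C2(C)C | intermediate
10 | diisopinocampheylborinate of (3S,4S)-3-(methoxymethoxy)non-1-en-4-ol | CCCCC[C@H](OB([C@H]1C[C@H]2C[C@@H]([C@@H]1C)C2(C)C)[C@H]1C[C@H]2C[C@@H]([C@@H]1C)C2(C)C)[C@@H](OCOC)C=C | intermediate
11 | (3S,4S)-3-(methoxymethoxy)non-1-en-4-ol | CCCCC[C@H](O)[C@@H](OCOC)C=C | intermediate
12 | tert-butyldimethyl{[(3S,4S)-3-(methoxymethoxy)non-1-en-4-yl]oxy}silane | CCCCC[C@H](O[Si](C)(C)C(C)(C)C)[C@@H](OCOC)C=C | intermediate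
13 | 1,2,4-trioxolane (secondary ozonide) of 12, mixture of epimers at the ring carbon | CCCCC[C@H](O[Si](C)(C)C(C)(C)C)[C@@H](OCOC)C1OCOO1 | intermediate
14 | (2R,3S)-3-(tert-butyldimethylsilyloxy)-2-(methoxymethoxy)octanal | CCCCC[C@H](O[Si](C)(C)C(C)(C)C)[C@@H](OCOC)C=O | intermediate
15 | (3S,4S)-4-(tert-butyldimethylsilyloxy)-3-(methoxymethoxy)non-1-yne | CCCCC[C@H](O[Si](C)(C)C(C)(C)C)[C@@H](OCOC)C#C | intermediate
16 | N-methoxy-N-methylcarbamoyl chloride | CON(C)C(Cl)=O | starting material
17 | 2-(trimethylsilyl)ethyl 5-{2-[(3S,4S)-4-(tert-butyldimethylsilyloxy)-3-(methoxymethoxy)non-1-yn-1-yl]-4-methoxy-3-[methoxy(methyl)carbamoyl]phenoxy}-2-methylbenzoate | CCCCC[C@H](O[Si](C)(C)C(C)(C)C)[C@@H](OCOC)C#Cc1c(Oc2ccc(C)c(c2)C(=O)OCC[Si](C)(C)C)ccc(OC)c1C(=O)N(C)OC | intermediate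
18 | 2-(trimethylsilyl)ethyl 5-{2-[(3S,4S)-4-(tert-butyldimethylsilyloxy)-3-(methoxymethoxy)non-1-yn-1-yl]-3-formyl-4-methoxyphenoxy}-2-methylbenzoate | CCCCC[C@H](O[Si](C)(C)C(C)(C)C)[C@@H](OCOC)C#Cc1c(Oc2ccc(C)c(c2)C(=O)OCC[Si](C)(C)C)ccc(OC)c1C=O | intermediate
19 | 2-(trimethylsilyl)ethyl 5-{2-[(1Z,3S,4S)-4-(tert-butyldimethylsilyloxy)-3-(methoxymethoxy)non-1-en-1-yl]-3-formyl-4-methoxyphenoxy}-2-methylbenzoate | CCCCC[C@H](O[Si](C)(C)C(C)(C)C)[C@@H](OCOC)/C=C\c1c(Oc2ccc(C)c(c2)C(=O)OCC[Si](C)(C)C)ccc(OC)c1C=O | intermediate
20 | 5-{3-formyl-2-[(1Z,3S,4S)-4-hydroxy-3-(methoxymethoxy)non-1-en-1-yl]-4-methoxyphenoxy}-2-methylbenzoic acid | CCCCC[C@H](O)[C@@H](OCOC)/C=C\c1c(Oc2ccc(C)c(c2)C(=O)O)ccc(OC)c1C=O | intermediate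
21 | mixed anhydride of 20 with 2,4,6-trichlorobenzoic acid | CCCCC[C@H](O)[C@@H](OCOC)/C=C\c1c(Oc2ccc(C)c(c2)C(=O)OC(=O)c3c(Cl)cc(Cl)cc3Cl)ccc(OC)c1C=O | intermediate
22 | 12-membered (Z)-lactone with ring B methyl ether and allylic methoxymethyl ether, S at both carbinol carbons | CCCCC[C@@H]1OC(=O)c2cc(ccc2C)Oc2ccc(OC)c(C=O)c2/C=C\[C@@H]1OCOC | intermediate
23 | CNP0238900.1: 12-membered (Z)-lactone with free allylic alcohol and ring B salicylaldehyde, S at both carbinol carbons | CCCCC[C@@H]1OC(=O)c2cc(ccc2C)Oc2ccc(O)c(C=O)c2/C=C\[C@@H]1O | target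

**Step count and risks**

Total: 13 steps. Longest linear sequence: 10 steps (hexanal, steps 4 to 7, then 8 to 13).

Steps most likely to fail:

1. Step 8 (proposed method). Palladation beside the methoxy group may be too slow, so that direct alkynylation of the iodide takes over. The carbamoyl chloride may fail to add to the palladacycle, or may be consumed by palladium-catalysed carbamoylation of the alkyne. The doubly ortho-substituted arylpalladium may cyclise onto ring A before the alkyne arrives. A bridge-substituted norbornene is the first cocatalyst variable to screen within the step.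

   The fallback makes the same two bonds one at a time by known reactions, before ring A is attached, because the ortho-toluate methyl of ring A would not survive an amide base. It sets out from 4. Silylation (i-Pr3SiCl, imidazole, DMF) gives triisopropyl(2-iodo-4-methoxyphenoxy)silane F1. Directed ortho-lithiation with lithium 2,2,6,6-tetramethylpiperidide in THF at −78 °C at the C–H flanked by iodine and methoxy (the bulky, non-coordinating silyl ether disfavours the other ortho site) and trapping with 16 gives 2-iodo-N,6-dimethoxy-N-methyl-3-(triisopropylsilyloxy)benzamide F2. Bu4NF gives 3-hydroxy-2-iodo-N,6-dimethoxy-N-methylbenzamide F3. Chan–Lam coupling with 3 under the conditions of step 3 gives 2-(trimethylsilyl)ethyl 5-{2-iodo-4-methoxy-3-[methoxy(methyl)carbamoyl]phenoxy}-2-methylbenzoate F4. Sonogashira coupling of F4 with 15 (PdCl2(PPh3)2, CuI, Et3N, 60 °C) comes back to the route at 17.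

2. Step 12. Intermolecular esterification may outrun ring closure, because the hindered toluoyl carbonyl and the secondary hydroxyl must meet across a rigid cis-styrene and diaryl ether frame.

   The fallback activates the alcohol instead of the acid, which requires the C4 epimer. It sets out from 19. HF·pyridine in THF/pyridine removes only the silyl ether and gives 2-(trimethylsilyl)ethyl 5-{3-formyl-2-[(1Z,3S,4S)-4-hydroxy-3-(methoxymethoxy)non-1-en-1-yl]-4-methoxyphenoxy}-2-methylbenzoate F5. Mitsunobu inversion (4-nitrobenzoic acid, PPh3, DIAD, toluene) gives the (1Z,3S,4R)-4-(4-nitrobenzoyloxy) ester F6. Methanolysis (K2CO3, MeOH, 0 °C) gives 2-(trimethylsilyl)ethyl 5-{3-formyl-2-[(1Z,3S,4R)-4-hydroxy-3-(methoxymethoxy)non-1-en-1-yl]-4-methoxyphenoxy}-2-methylbenzoate F7. Bu4NF gives 5-{3-formyl-2-[(1Z,3S,4R)-4-hydroxy-3-(methoxymethoxy)non-1-en-1-yl]-4-methoxyphenoxy}-2-methylbenzoic acid F8. Mitsunobu macrolactonisation of F8 (PPh3, DIAD, toluene, slow addition, high dilution) closes the ring with inversion at C4 and comes back to the route at 22.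

3. Step 13. The boron Lewis acid may ionise the allylic C–O bond that is conjugated with the styrene, leading to chloride substitution or alkene isomerisation, or may open the lactone.

   The fallback removes the two ethers separately by milder, mechanistically different reagents. It sets out from 22. Pyridinium p-toluenesulfonate in t-BuOH at 80 °C hydrolyses only the acetal and gives the 12-membered (Z)-lactone with free allylic alcohol and ring B methyl ether F9. MgI2·OEt2 in toluene/Et2O at 60 °C, chelated by the formyl group, then demethylates the neighbouring ether and comes back to the route at 23.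

Further compounds
F1 | step 8 | triisopropyl(2-iodo-4-methoxyphenoxy)silane | COc1ccc(O[Si](C(C)C)(C(C)C)C(C)C)c(I)c1
F2 | step 8 | 2-iodo-N,6-dimethoxy-N-methyl-3-(triisopropylsilyloxy)benzamide | CON(C)C(=O)c1c(OC)ccc(O[Si](C(C)C)(C(C)C)C(C)C)c1I
F3 | step 8 | 3-hydroxy-2-iodo-N,6-dimethoxy-N-methylbenzamide | CON(C)C(=O)c1c(OC)ccc(O)c1I
F4 | step 8 | 2-(trimethylsilyl)ethyl 5-{2-iodo-4-methoxy-3-[methoxy(methyl)carbamoyl]phenoxy}-2-methylbenzoate | CON(C)C(=O)c1c(OC)ccc(Oc2ccc(C)c(c2)C(=O)OCC[Si](C)(C)C)c1I
F5 | step 12 | 2-(trimethylsilyl)ethyl 5-{3-formyl-2-[(1Z,3S,4S)-4-hydroxy-3-(methoxymethoxy)non-1-en-1-yl]-4-methoxyphenoxy}-2-methylbenzoate | CCCCC[C@H](O)[C@@H](OCOC)/C=C\c1c(Oc2ccc(C)c(c2)C(=O)OCC[Si](C)(C)C)ccc(OC)c1C=O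
F6 | step 12 | 2-(trimethylsilyl)ethyl 5-{3-formyl-4-methoxy-2-[(1Z,3S,4R)-3-(methoxymethoxy)-4-(4-nitrobenzoyloxy)non-1-en-1-yl]phenoxy}-2-methylbenzoate | CCCCC[C@@H](OC(=O)c3ccc(cc3)[N+](=O)[O-])[C@@H](OCOC)/C=C\c1c(Oc2ccc(C)c(c2)C(=O)OCC[Si](C)(C)C)ccc(OC)c1C=O
F7 | step 12 | 2-(trimethylsilyl)ethyl 5-{3-formyl-2-[(1Z,3S,4R)-4-hydroxy-3-(methoxymethoxy)non-1-en-1-yl]-4-methoxyphenoxy}-2-methylbenzoate | CCCCC[C@@H](O)[C@@H](OCOC)/C=C\c1c(Oc2ccc(C)c(c2)C(=O)OCC[Si](C)(C)C)ccc(OC)c1C=O
F8 | step 12 | 5-{3-formyl-2-[(1Z,3S,4R)-4-hydroxy-3-(methoxymethoxy)non-1-en-1-yl]-4-methoxyphenoxy}-2-methylbenzoic acid | CCCCC[C@@H](O)[C@@H](OCOC)/C=C\c1c(Oc2ccc(C)c(c2)C(=O)O)ccc(OC)c1C=O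
F9 | step 13 | 12-membered (Z)-lactone with free allylic alcohol and ring B methyl ether, S at both carbinol carbons | CCCCC[C@@H]1OC(=O)c2cc(ccc2C)Oc2ccc(OC)c(C=O)c2/C=C\[C@@H]1O
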